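## Structural features

The target 16 is an achiral biflavone ether: two 5-hydroxy-7-methoxyflavone units (unit 1 = rings A, C, B; unit 2 = rings D, E, F) are joined by one diaryl ether oxygen running from C4' of ring B to C8'' of ring D. There is no stereocenter and no hindered axis, so the whole problem is regiochemistry and the differentiation of oxygens. Ring D is pentasubstituted: the aryloxy group at C8'' sits between the 7''-methoxy group and O1'', and only C6''–H remains. Placing the ether at C8'' and not at C6'', and making this hindered unsymmetrical ether at all, is the real difficulty. Five phenolic oxygens must end in three states: two methyl ethers (O7, O7''), two hydroxyls chelated to the C4 and C4'' carbonyls (O5, O5'') and one free hydroxyl (O4'''). The fragile parts are the pyranone rings C and E (vinylogous esters that accept nucleophiles at C2/C2'' and open in hot alkali) and ring D, which strong acid can open and re-close the other way round (Wessely–Moser shift of the ether to C6'') and which passes through an air-sensitive quinol stage. The key step exploits that C4 is a carbonyl carbon on C4a, whose ring A neighbours C5 and C8a both carry oxygen while C7 carries the methoxy group. Ring A plus C4 is therefore mirror-symmetric 2,6-dihydroxy-4-methoxybenzaldehyde, whose formyl carbon can be made an acyl nucleophile; either hydroxyl can become O1 and the other becomes the 5-hydroxyl.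

## Logic of the disconnections

16 to 15: the O4'''–CH2 bond of a benzyl ether is cut. O4''' is the only phenol not shielded by chelation, and benzyl is stable to base, acid, persulfate and the rhodium step. The gain is a one-step, neutral end game. The demand is that hydrogenolysis must stop before C2=C3 or C2''=C3'' is saturated.

15 to 2 and 13: the C3–C4 and O1–C2 bonds of ring C are cut, through diketone 14. This is the convergent cut: it separates a small symmetric piece from everything else and arrives directly at the flavone oxidation level. The forward step must activate the formyl C–H bond of 2 in preference to every aryl C–H bond and must join 2 to 13 faster than 13 couples with itself. The 5''-hydroxyl of 13 is left free on purpose: 2 and 15 carry the same chelating hydroxy-ketone motif, so masking it would add steps and remove no chelator.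

13 to 11: the bond between the ring B carbonyl carbon and the ylide carbon is cut, through 12. Acyl transfer to the sulfur ylide reagent is the standard entry, but the same reagent is a conjugate nucleophile toward pyranone E. The forward step is therefore run at 0 °C on the reactive acyl donor 12 rather than on a methyl ester at reflux. The first equivalent of reagent deprotonates O5''–H, and the resulting phenoxide lowers the electrophilicity of ring E. This is the point where the route to the precursor is redesigned.

11 to 8 and 9: the O–C4' bond is cut, through 10. Ring B carries a para acceptor, so it can be the electrophile of a nucleophilic aromatic substitution, and O8'' of 8 is the nucleophile. The chelated, peri-hindered O5'' does not compete. The demand is that a di-ortho-substituted, oxidation-prone phenoxide attacks a moderately activated fluoroarene, so oxygen is excluded and the ester is cleaved in the same pot.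

8 to 6: the C8–O bond is cut, through 7. Persulfate hydroxylation goes para to a phenoxide, and the only phenol of 6 is O5–H, whose para position is C8. The mechanism thus settles the C8 against C6 question that is the core difficulty of ring D. The price is moderate conversion, with recovery of unchanged 6.

6 to 3 and 4: the C2–C3 and O1–C2 bonds of ring E are cut, through 5. Enolate acylation followed by cyclodehydration reduces unit 2 to two commercial materials, and the symmetry of 3 removes any ambiguity in ring closure. The demand is acylation on carbon, met by using the polyanion.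

2 to 1: the O–CH3 bond at the 4-oxygen is cut. The 4-hydroxyl of 1 is the most acidic and the only one not hydrogen-bonded, so one equivalent of base and methylating agent should select it. The demand is stopping at the monoether.

## Other disconnections considered

Alternative 1: The cut is the C4a–C8a bond of ring A. In the forward key step the pyrone A2 is opened by Mg(OMe)2 in methanol to a magnesium-chelated diketo ester. Its central methylene attacks the ester carbonyl (Claisen closure of a six-membered ring), and aromatisation gives chalcone A1.
- In its favour: it builds the benzene ring itself, and the methyl enol ether of the pyrone fixes the methoxy group para to the acyl carbon without any selective methylation. It needs no precious metal. On these points it is the equal or the better of the chosen plan, and it uses the same symmetry of ring A.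
- Against it here: unit 2 must survive methoxide in hot methanol, so the 5''-oxygen has to be a methyl ether (as in A1) that is removed later, and the enone chain of A2 is open to methoxide addition. A1 is also one oxidation level below a flavone, so an oxidative ring C closure must follow.
- Comparison: the alternative forms one ring and one skeletal bond by ordinary carbanion chemistry; the chosen step forms one ring and two bonds by polarity reversal at the formyl carbon. In step economy the alternative needs roughly three steps between the diaryl ether and its key step (aldehyde, two-carbon extension, pyrone acylation) and two or three after it, against one before (step 5) and one after (step 7).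

Alternative 2: The cuts are C2=C3 and C2''=C3''. In the forward key step the bis-phosphorane A4, with the ring B and ring F carboxyls as aryl esters on the ortho oxygens of rings A and D, is heated. Each ylide carbon attacks its neighbouring ester carbonyl (intramolecular Wittig) and A3 forms with loss of two molecules of triphenylphosphine oxide.
- In its favour: two rings close in one neutral, metal-free operation, and O1 and O1'' are already in place, so closure has no regiochemical question. In rings formed per step it is better than the chosen plan.
- Against it here: A4 is as hard to make as the target. It needs a ring D acetophenone oxygenated ortho, not para, to its phenol (persulfate para-hydroxylation does not apply), two phosphoranylidene-acetyl groups, and two different aroyl groups placed on two specific phenols without acylation of the ylide carbons. Both 5-oxygens must be methyl ethers, so A3 still needs a twofold selective 5-O-demethylation besides debenzylation. Electron-rich aryl esters are poor Wittig acceptors.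
- Comparison: it is linear, where the chosen plan joins two halves of similar size in the key step, and it is clearly longer.

Alternative 3: The cut is the C4a''–C4'' bond of ring E. The symmetric resorcinol A6 adds through one hydroxyl to the ring F propiolate A7. The derived (Z)-acid A8 is activated with trifluoroacetic anhydride and acylates the ring ortho to the enol ether oxygen (Friedel–Crafts), giving A5.
- In its favour: the aryloxy group lies between the two equivalent hydroxyls of A6, so the ether is at C8'' by construction, with no quinol and no persulfate step. On this point it is better than steps 3 and 4 of the chosen plan.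
- Against it here: the methoxy group of A6 is para to the aryloxy carbon and therefore ends at C5'', while the free hydroxyl ends at C7''. A5 is thus the 7''-hydroxy-5''-methoxy isomer, the reverse of what 16 needs, and must be corrected by O7''-methylation and selective O5''-demethylation. A6 requires a 2-oxygenated phloroglucinol derivative (several steps), only the Z acid can close, and the acidic closure puts the benzyl ether at risk. A7 is best a tert-butyl ester so that the acrylate can be freed beside the methyl benzoate.
- Comparison: the alternative replaces only the way to unit 2 (steps 2 to 4 here) by a longer sequence and still needs a ring C construction such as the chosen key step. Mechanistically its closure is a simple electrophilic substitution with no catalyst risk.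

Key step: step 6

Remark: unprimed locants are used for unit 1 and double- or triple-primed locants for unit 2. The structures of 2, 13 and 15 were checked against the target atom by atom and are used unchanged; the only mismatch found is the oxygen pattern of A5 noted above.

## Route

Step 1
Reactants: 1 2,4,6-trihydroxybenzaldehyde
Product: 2 2,6-dihydroxy-4-methoxybenzaldehyde
Conditions: Me2SO4 (1.0 equiv), K2CO3 (1.0 equiv), acetone, 0 to 20 °C
Reagents that add atoms: dimethyl sulfate, COS(=O)(=O)OC
Why: Williamson O-methylation under pKa control: the 4-hydroxyl, para to the formyl group and not hydrogen-bonded, is ionised first by one equivalent of carbonate, while the 2- and 6-hydroxyls are tied to C=O and less nucleophilic.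

Step 2
Reactants: 3 2',6'-dihydroxy-4'-methoxyacetophenone; 4 4-(benzyloxy)benzoyl chloride
Product: 6 2-[4-(benzyloxy)phenyl]-5-hydroxy-7-methoxy-4H-chromen-4-one, via 1,3-diketone 5 (not isolated)
Conditions: LiN(SiMe3)2 (4.2 equiv), THF, −78 °C; 4, −78 to 20 °C; aq. HCl, extraction, solvent switch (crude 5 not purified); p-TsOH·H2O (0.2 equiv), toluene, 110 °C, Dean–Stark
Reagents that add atoms: none
Why: Baker–Venkataraman-type flavone synthesis in its polyanion form: the trilithio derivative of 3 (two phenoxides and the ketone enolate) is acylated on carbon by 4 to give 5, and acid-catalysed cyclodehydration closes ring E. Because 3 is symmetric, either hydroxyl closes to the same 5-hydroxy-7-methoxy ring, and the benzyl ether tolerates catalytic sulfonic acid in toluene.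

Step 3
Reactants: 6 2-[4-(benzyloxy)phenyl]-5-hydroxy-7-methoxy-4H-chromen-4-one
Product: 8 2-[4-(benzyloxy)phenyl]-5,8-dihydroxy-7-methoxy-4H-chromen-4-one, via aryl sulfate 7 (not isolated)
Conditions: K2S2O8 (1.5 equiv), KOH (5 equiv), H2O–pyridine, 15–20 °C; pH 5, unchanged 6 filtered off for re-use; filtrate, conc. HCl, Na2SO3, 80 °C
Reagents that add atoms: potassium peroxodisulfate, [K+].[K+].[O-]S(=O)(=O)OOS(=O)(=O)[O-]
Why: Elbs persulfate oxidation: the 5-phenoxide attacks a peroxide oxygen through its para carbon, C8, the only position para to a free phenol in 6, giving sulfate 7. Acid hydrolysis frees the quinol while sulfite keeps it reduced; the cold alkaline and brief warm acidic conditions should leave the benzyl ether and the pyranone intact.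

Step 4
Reactants: 8 2-[4-(benzyloxy)phenyl]-5,8-dihydroxy-7-methoxy-4H-chromen-4-one; 9 methyl 4-fluorobenzoate
Product: 11 4-({2-[4-(benzyloxy)phenyl]-5-hydroxy-7-methoxy-4-oxo-4H-chromen-8-yl}oxy)benzoic acid, via methyl ester 10 (not isolated)
Conditions: 9 (1.3 equiv), Cs2CO3 (2.5 equiv), degassed DMSO, Ar, 110 °C; then LiOH·H2O (6 equiv), H2O–THF, 50 °C; 1 M HCl to pH 2
Reagents that add atoms: lithium hydroxide, [Li+].[OH-]
Why: Nucleophilic aromatic substitution (addition–elimination) of the 8-phenoxide on the fluoroarene activated by its para ester; the 5-hydroxyl is hydrogen-bonded to C4=O and peri-hindered, so O8 should react alone. Saponification in the same pot gives the acid, which the pyranone should survive at 50 °C, and exclusion of air protects the quinol dianion.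

Step 5
Reactants: 11 4-({2-[4-(benzyloxy)phenyl]-5-hydroxy-7-methoxy-4-oxo-4H-chromen-8-yl}oxy)benzoic acid
Product: 13 dimethylsulfoxonium 2-oxo-2-[4-({2-[4-(benzyloxy)phenyl]-5-hydroxy-7-methoxy-4-oxo-4H-chromen-8-yl}oxy)phenyl]ethylide, via acyl imidazolide 12 (not isolated)
Conditions: CDI (1.15 equiv), DMF, 20 °C; added to Me3S(O)I (4.0 equiv)/KOtBu (3.9 equiv) (THF, 65 °C, then 0 °C); 0 to 20 °C; aq. NH4Cl
Reagents that add atoms: trimethylsulfoxonium iodide, C[S+](C)(C)=O.[I-]; 1,1'-carbonyldiimidazole, O=C(n1ccnc1)n1ccnc1 (its imidazole is carried only by 12)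
Why: Acyl transfer from an N-acylimidazole to dimethylsulfoxonium methylide (Corey–Chaykovsky ylide acylation): one equivalent of ylide deprotonates O5''–H, one is acylated and one deprotonates the acylsulfoxonium salt to the stabilised ylide. The reactive imidazolide allows 0 °C, and the 5''-phenoxide deactivates pyranone E, so conjugate addition at C2''=C3'' should not compete.

Step 6
Reactants: 2 2,6-dihydroxy-4-methoxybenzaldehyde; 13 dimethylsulfoxonium 2-oxo-2-[4-({2-[4-(benzyloxy)phenyl]-5-hydroxy-7-methoxy-4-oxo-4H-chromen-8-yl}oxy)phenyl]ethylide
Product: 15 2-[4-({2-[4-(benzyloxy)phenyl]-5-hydroxy-7-methoxy-4-oxo-4H-chromen-8-yl}oxy)phenyl]-5-hydroxy-7-methoxy-4H-chromen-4-one, via 1,3-diketone 14 (not isolated)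
Conditions: 2 (2.5 equiv), [Cp*RhCl2]2 (5 mol %), AgSbF6 (20 mol %), AcOH (2 equiv), ClCH2CH2Cl, 80 °C, 13 added over 3 h; then p-TsOH·H2O (1 equiv), 80 °C
Reagents that add atoms: none
Why: Chloride abstraction by AgSbF6 gives a cationic Cp*Rh species of trivalent rhodium that binds one phenoxide of 2 and cleaves the adjacent formyl C–H bond by concerted metalation–deprotonation to a five-membered acyl(aryloxy)rhodacycle, which makes the aldehyde carbon an acyl nucleophile. Ylide 13 binds through carbon, loses dimethyl sulfoxide to give a rhodium carbene, and 1,1-migratory insertion of the acyl group forms the C3–C4 bond; protonolysis by AcOH releases diketone 14 and returns the catalyst with no change of oxidation state and no external oxidant. Acid then closes ring C by attack of a ring A hydroxyl on the ring B aroyl carbonyl (6-exo-trig hemiketal formation) and loss of water, which forms O1–C2. The closest known reaction type is the annulation of salicylaldehydes with aroyl sulfoxonium ylides to flavones under [Cp*RhCl2]2 and a silver salt. No stereocenter is formed. Regiochemistry is not at issue because 2 is symmetric: whichever hydroxyl directs and closes, the other becomes the chelated 5-hydroxyl. The step needs formyl C–H over aryl C–H activation and cross-coupling over self-coupling of 13; the first is secured because only the salicylaldehyde can form the five-membered O,C-chelate (O5'' would need a four-membered ring to reach C6''–H, and C5'' is blocked for ketone direction), the second by the excess of 2 and slow addition of 13.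

Step 7
Reactants: 15 2-[4-({2-[4-(benzyloxy)phenyl]-5-hydroxy-7-methoxy-4-oxo-4H-chromen-8-yl}oxy)phenyl]-5-hydroxy-7-methoxy-4H-chromen-4-one
Product: 16 5-hydroxy-2-[4-({5-hydroxy-2-(4-hydroxyphenyl)-7-methoxy-4-oxo-4H-chromen-8-yl}oxy)phenyl]-7-methoxy-4H-chromen-4-one
Conditions: H2 (1 atm), Pd/C (10 wt %), THF–MeOH, 20 °C
Reagents that add atoms: none
Why: Hydrogenolysis of the benzyl aryl ether over palladium on carbon; the flavone C2=C3 bonds, the methyl ethers and the diaryl ether should be inert at one atmosphere and room temperature, and the reaction is stopped after uptake of one equivalent.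

## Compound list

1 | 2,4,6-trihydroxybenzaldehyde | O=Cc1c(O)cc(O)cc1O | starting material
2 | 2,6-dihydroxy-4-methoxybenzaldehyde | COc1cc(O)c(C=O)c(O)c1 | intermediate
3 | 2',6'-dihydroxy-4'-methoxyacetophenone | CC(=O)c1c(O)cc(OC)cc1O | starting material
4 | 4-(benzyloxy)benzoyl chloride | O=C(Cl)c1ccc(OCc2ccccc2)cc1 | starting material
5 | 1-[4-(benzyloxy)phenyl]-3-(2,6-dihydroxy-4-methoxyphenyl)propane-1,3-dione | COc1cc(O)c(C(=O)CC(=O)c2ccc(OCc3ccccc3)cc2)c(O)c1 | intermediate (not isolated)
6 | 2-[4-(benzyloxy)phenyl]-5-hydroxy-7-methoxy-4H-chromen-4-one | COc1cc(O)c2c(=O)cc(-c3ccc(OCc4ccccc4)cc3)oc2c1 | intermediate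
7 | potassium 2-[4-(benzyloxy)phenyl]-5-hydroxy-7-methoxy-4-oxo-4H-chromen-8-yl sulfate | COc1cc(O)c2c(=O)cc(-c3ccc(OCc4ccccc4)cc3)oc2c1OS(=O)(=O)[O-].[K+] | intermediate (not isolated)
8 | 2-[4-(benzyloxy)phenyl]-5,8-dihydroxy-7-methoxy-4H-chromen-4-one | COc1cc(O)c2c(=O)cc(-c3ccc(OCc4ccccc4)cc3)oc2c1O | intermediate
9 | methyl 4-fluorobenzoate | COC(=O)c1ccc(F)cc1 | starting material
10 | methyl 4-({2-[4-(benzyloxy)phenyl]-5-hydroxy-7-methoxy-4-oxo-4H-chromen-8-yl}oxy)benzoate | COC(=O)c1ccc(Oc2c(OC)cc(O)c3c(=O)cc(-c4ccc(OCc5ccccc5)cc4)oc23)cc1 | intermediate (not isolated)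
11 | 4-({2-[4-(benzyloxy)phenyl]-5-hydroxy-7-methoxy-4-oxo-4H-chromen-8-yl}oxy)benzoic acid | OC(=O)c1ccc(Oc2c(OC)cc(O)c3c(=O)cc(-c4ccc(OCc5ccccc5)cc4)oc23)cc1 | intermediate
12 | 1-[4-({2-[4-(benzyloxy)phenyl]-5-hydroxy-7-methoxy-4-oxo-4H-chromen-8-yl}oxy)benzoyl]-1H-imidazole | O=C(c1ccc(Oc2c(OC)cc(O)c3c(=O)cc(-c4ccc(OCc5ccccc5)cc4)oc23)cc1)n1ccnc1 | intermediate (not isolated)
13 | dimethylsulfoxonium 2-oxo-2-[4-({2-[4-(benzyloxy)phenyl]-5-hydroxy-7-methoxy-4-oxo-4H-chromen-8-yl}oxy)phenyl]ethylide | CS(C)(=O)=CC(=O)c1ccc(Oc2c(OC)cc(O)c3c(=O)cc(-c4ccc(OCc5ccccc5)cc4)oc23)cc1 | intermediate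
14 | 1-(2,6-dihydroxy-4-methoxyphenyl)-3-[4-({2-[4-(benzyloxy)phenyl]-5-hydroxy-7-methoxy-4-oxo-4H-chromen-8-yl}oxy)phenyl]propane-1,3-dione | COc1cc(O)c(C(=O)CC(=O)c2ccc(Oc3c(OC)cc(O)c4c(=O)cc(-c5ccc(OCc6ccccc6)cc5)oc34)cc2)c(O)c1 | intermediate (not isolated)
15 | 2-[4-({2-[4-(benzyloxy)phenyl]-5-hydroxy-7-methoxy-4-oxo-4H-chromen-8-yl}oxy)phenyl]-5-hydroxy-7-methoxy-4H-chromen-4-one | COc1cc(O)c2c(=O)cc(-c3ccc(Oc4c(OC)cc(O)c5c(=O)cc(-c6ccc(OCc7ccccc7)cc6)oc45)cc3)oc2c1 | intermediate
16 | 5-hydroxy-2-[4-({5-hydroxy-2-(4-hydroxyphenyl)-7-methoxy-4-oxo-4H-chromen-8-yl}oxy)phenyl]-7-methoxy-4H-chromen-4-one | COc1cc(O)c2c(=O)cc(-c3ccc(Oc4c(OC)cc(O)c5c(=O)cc(-c6ccc(O)cc6)oc45)cc3)oc2c1 | target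

## Step count and least certain steps

Total: 7 steps. Longest linear sequence: 6 steps (steps 2 to 7, from 3 and 4 to 16); step 1 is a one-step side branch.

Step 6 (key step). The catalyst may be held back by O,O-chelation to the hydroxy-ketone motifs of 13, 2 and 15, so turnover may stall. Ylide 13 may also couple with itself through ortho C–H activation of ring B directed by its own carbonyl, or be protonated and lost before it meets the rhodacycle. The fallback uses normal polarity and sets out from 11 and 3. Acid 11 is converted with oxalyl chloride and catalytic DMF in CH2Cl2 into 4-({2-[4-(benzyloxy)phenyl]-5-hydroxy-7-methoxy-4-oxo-4H-chromen-8-yl}oxy)benzoyl chloride F1. F1 is added at −78 °C to an excess of the polyanion of 3 (LiN(SiMe3)2, THF), so that acylation on carbon gives 14. Heating with p-TsOH·H2O in toluene then closes ring C, and the route is rejoined at 15.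

Step 5. Conjugate addition of the methylide to C2'' (cyclopropanation or opening of pyranone E) may compete with acyl transfer if the acyl imidazolide reacts slowly, and the potassium 5''-phenoxide may be acylated or may precipitate. The fallback brings in ring B at the aldehyde level and sets out from 8. Substitution on 4-fluorobenzaldehyde (K2CO3, DMF, 90 °C, argon) should give 4-({2-[4-(benzyloxy)phenyl]-5-hydroxy-7-methoxy-4-oxo-4H-chromen-8-yl}oxy)benzaldehyde F2. Claisen–Schmidt condensation of F2 with 3 (KOH, EtOH–THF, 20 °C) should give (E)-1-(2,6-dihydroxy-4-methoxyphenyl)-3-[4-({2-[4-(benzyloxy)phenyl]-5-hydroxy-7-methoxy-4-oxo-4H-chromen-8-yl}oxy)phenyl]prop-2-en-1-one F3. Oxidative cyclisation with catalytic I2 in DMSO at 120 °C rejoins the route at 15.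

Step 3. Persulfate oxidations stop at partial conversion and can over-oxidise the quinol to the quinone and to polymeric material. The warm acid used to cleave the sulfate may also begin to remove the benzyl group. The fallback installs the C8'' oxygen by halogenation and copper catalysis and sets out from 6.
- O-methylation (MeI, K2CO3, DMF, 60 °C) gives 2-[4-(benzyloxy)phenyl]-5,7-dimethoxy-4H-chromen-4-one F4.
- Iodination with N-iodosuccinimide and catalytic CF3CO2H in MeCN, which goes to C8 once O5 is etherified, gives 2-[4-(benzyloxy)phenyl]-8-iodo-5,7-dimethoxy-4H-chromen-4-one F5.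
- Ullmann etherification with methyl 4-hydroxybenzoate (CuI as the source of monovalent copper, picolinic acid, K3PO4, DMSO, 90 °C) gives methyl 4-({2-[4-(benzyloxy)phenyl]-5,7-dimethoxy-4-oxo-4H-chromen-8-yl}oxy)benzoate F6.
- Chelation-controlled 5''-O-demethylation with MgI2·OEt2 in THF at 60 °C rejoins the route at 10, which is saponified as in step 4 to 11.

This path also avoids the substitution of step 4.

Step 4. The ester is only a moderate activator and the phenoxide is flanked on both sides, so substitution may be slow. During long heating, the quinol dianion may be oxidised by traces of air or the pyranone opened by base. The fallback replaces addition–elimination by metal-free ligand coupling at trivalent iodine and sets out from 8. Treatment with KOtBu and bis[4-(methoxycarbonyl)phenyl]iodonium trifluoromethanesulfonate in THF at 0 to 20 °C should arylate O8 and give 10 directly; no new compound is made (F0). Saponification as in step 4 then leads to 11.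

## Further compounds

F1 | step 6 | 4-({2-[4-(benzyloxy)phenyl]-5-hydroxy-7-methoxy-4-oxo-4H-chromen-8-yl}oxy)benzoyl chloride | O=C(Cl)c1ccc(Oc2c(OC)cc(O)c3c(=O)cc(-c4ccc(OCc5ccccc5)cc4)oc23)cc1
F2 | step 5 | 4-({2-[4-(benzyloxy)phenyl]-5-hydroxy-7-methoxy-4-oxo-4H-chromen-8-yl}oxy)benzaldehyde | O=Cc1ccc(Oc2c(OC)cc(O)c3c(=O)cc(-c4ccc(OCc5ccccc5)cc4)oc23)cc1
F3 | step 5 | (E)-1-(2,6-dihydroxy-4-methoxyphenyl)-3-[4-({2-[4-(benzyloxy)phenyl]-5-hydroxy-7-methoxy-4-oxo-4H-chromen-8-yl}oxy)phenyl]prop-2-en-1-one | COc1cc(O)c(C(=O)/C=C/c2ccc(Oc3c(OC)cc(O)c4c(=O)cc(-c5ccc(OCc6ccccc6)cc5)oc34)cc2)c(O)c1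
F4 | step 3 | 2-[4-(benzyloxy)phenyl]-5,7-dimethoxy-4H-chromen-4-one | COc1cc(OC)c2c(=O)cc(-c3ccc(OCc4ccccc4)cc3)oc2c1
F5 | step 3 | 2-[4-(benzyloxy)phenyl]-8-iodo-5,7-dimethoxy-4H-chromen-4-one | COc1cc(OC)c2c(=O)cc(-c3ccc(OCc4ccccc4)cc3)oc2c1I
F6 | step 3 | methyl 4-({2-[4-(benzyloxy)phenyl]-5,7-dimethoxy-4-oxo-4H-chromen-8-yl}oxy)benzoate | COC(=O)c1ccc(Oc2c(OC)cc(OC)c3c(=O)cc(-c4ccc(OCc5ccccc5)cc4)oc23)cc1
F0 | step 4 | none | none
A1 | alternative 1 | (E)-1-(2,6-dihydroxy-4-methoxyphenyl)-3-[4-({2-[4-(benzyloxy)phenyl]-5,7-dimethoxy-4-oxo-4H-chromen-8-yl}oxy)phenyl]prop-2-en-1-one | COc1cc(O)c(C(=O)/C=C/c2ccc(Oc3c(OC)cc(OC)c4c(=O)cc(-c5ccc(OCc6ccccc6)cc5)oc34)cc2)c(O)c1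
A2 | alternative 1 | 6-{(3E)-4-[4-({2-[4-(benzyloxy)phenyl]-5,7-dimethoxy-4-oxo-4H-chromen-8-yl}oxy)phenyl]-2-oxobut-3-en-1-yl}-4-methoxy-2H-pyran-2-one | COC1=CC(=O)OC(CC(=O)/C=C/c2ccc(Oc3c(OC)cc(OC)c4c(=O)cc(-c5ccc(OCc6ccccc6)cc5)oc34)cc2)=C1
A3 | alternative 2 | 2-[4-({2-[4-(benzyloxy)phenyl]-5,7-dimethoxy-4-oxo-4H-chromen-8-yl}oxy)phenyl]-5,7-dimethoxy-4H-chromen-4-one | COc1cc(OC)c2c(=O)cc(-c3ccc(Oc4c(OC)cc(OC)c5c(=O)cc(-c6ccc(OCc7ccccc7)cc6)oc45)cc3)oc2c1
A4 | alternative 2 | 3,5-dimethoxy-2-[(triphenylphosphoranylidene)acetyl]phenyl 4-{2-[4-(benzyloxy)benzoyloxy]-4,6-dimethoxy-3-[(triphenylphosphoranylidene)acetyl]phenoxy}benzoate | COc1cc(OC)c(C(=O)C=P(c2ccccc2)(c2ccccc2)c2ccccc2)c(OC(=O)c2ccc(Oc3c(OC)cc(OC)c(C(=O)C=P(c4ccccc4)(c4ccccc4)c4ccccc4)c3OC(=O)c3ccc(OCc4ccccc4)cc3)cc2)c1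
A5 | alternative 3 | methyl 4-({2-[4-(benzyloxy)phenyl]-7-hydroxy-5-methoxy-4-oxo-4H-chromen-8-yl}oxy)benzoate | COC(=O)c1ccc(Oc2c(O)cc(OC)c3c(=O)cc(-c4ccc(OCc5ccccc5)cc4)oc23)cc1
A6 | alternative 3 | methyl 4-(2,6-dihydroxy-4-methoxyphenoxy)benzoate | COC(=O)c1ccc(Oc2c(O)cc(OC)cc2O)cc1
A7 | alternative 3 | tert-butyl 3-[4-(benzyloxy)phenyl]prop-2-ynoate | CC(C)(C)OC(=O)C#Cc1ccc(OCc2ccccc2)cc1
A8 | alternative 3 | (2Z)-3-[4-(benzyloxy)phenyl]-3-{3-hydroxy-5-methoxy-2-[4-(methoxycarbonyl)phenoxy]phenoxy}prop-2-enoic acid | OC(=O)/C=C(\Oc1cc(OC)cc(O)c1Oc1ccc(C(=O)OC)cc1)c1ccc(OCc2ccccc2)cc1
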